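**Retrosynthetic overview**

1. Target 28 ⇐ 27 (hydrogenolysis of two aryl benzyl ethers) ⇐ 26 (tertiary silyl ether) ⇐ acid 22. The E-propenyl group of 22 is cut down to the C5 hydroxymethyl and ring C is closed by lactonisation (O1–C2) in step 15, the only ring-forming event; rings A and B are bought.
2. 22 ⇐ allylic silyl glyoxylate 14 + benzylmagnesium reagent 18 in one flask: C3–CH2(ring A) by 1,2-addition to the acylsilane, silicon shift from C3 to oxygen, then C3–C4 by [3,3] shift of the ester enolate so formed.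
3. Feature used: the fully substituted carbinol carbon C3 of the lactone (ring C: O1–C2(=O)–C3–C4–C5) is the α-carbon of a glycolic acid unit. Besides OH and the C2 carbonyl it carries two unlike carbon substituents (the CH2 of ring A and ring carbon C4), so one glyoxylate carbon can be attacked as a ketone-type electrophile and then react as an ester enolate.
4. 14 ⇐ (S,Z)-allylic alcohol 8 (bromoacetate, diazo ester, C-silylation, dioxirane oxidation) ⇐ alkynol 7 (Lindlar) ⇐ benzylic bromide 4 (from syringaldehyde 1) + (S)-but-3-yn-2-ol 5; 18 ⇐ vanillyl alcohol 15.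
5. Stereochemistry: the bought (S)-carbinol centre of 5 is relayed through the Z-alkene into C4 and, together with the enolate geometry, into C3; it is consumed in the rearrangement.

Key step: step 13

Remark: C2–C5 follow the lactone numbering (O1 ring oxygen, C2 carbonyl). The target SMILES is read as (3S,4S), i.e. the two benzyl groups trans on ring C and the 3-hydroxyl cis to the C4 benzyl group.

**Route**

Step 1
Reactants: 1 syringaldehyde
Product: 2 4-(benzyloxy)-3,5-dimethoxybenzaldehyde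
Conditions: BnBr, K2CO3, DMF, 60 °C
Reagents that add atoms: benzyl bromide, BrCc1ccccc1
Why: Williamson ether synthesis on the phenoxide, the only acidic site, should mask the ring B phenol as a benzyl ether that lasts until the final hydrogenolysis.

Step 2
Reactants: 2 4-(benzyloxy)-3,5-dimethoxybenzaldehyde
Product: 3 [4-(benzyloxy)-3,5-dimethoxyphenyl]methanol
Conditions: NaBH4, MeOH/THF, 0 °C
Reagents that add atoms: none
Why: Borohydride reduction of an aromatic aldehyde to the benzylic alcohol is fast and leaves the ethers untouched.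

Step 3
Reactants: 3 [4-(benzyloxy)-3,5-dimethoxyphenyl]methanol
Product: 4 4-(benzyloxy)-3,5-dimethoxybenzyl bromide
Conditions: PBr3, Et2O, 0 °C; used crude
Reagents that add atoms: phosphorus tribromide, BrP(Br)Br
Why: Bromination with PBr3 (bromide displacement of the phosphite ester) is facile at an electron-rich benzylic carbon, and the labile bromide is carried on without storage.

Step 4
Reactants: 4 4-(benzyloxy)-3,5-dimethoxybenzyl bromide; 5 (S)-but-3-yn-2-ol
Product: 7 (S)-5-[4-(benzyloxy)-3,5-dimethoxyphenyl]pent-3-yn-2-ol, via bis(bromomagnesium) alkynide alkoxide 6 (not isolated)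
Conditions: 5 (1.3 equiv), EtMgBr (2.6 equiv), THF, 0 → 23 °C; CuI (10 mol %), then 4, THF, 50 °C; aq. NH4Cl
Reagents that add atoms: none
Why: Copper-catalysed coupling of an alkynylmagnesium halide with a benzylic bromide forms the C(sp)–C(sp3) bond at carbon while the magnesium alkoxide stays inert, and the (S)-carbinol centre is not touched.

Step 5
Reactants: 7 (S)-5-[4-(benzyloxy)-3,5-dimethoxyphenyl]pent-3-yn-2-ol
Product: 8 (S,Z)-5-[4-(benzyloxy)-3,5-dimethoxyphenyl]pent-3-en-2-ol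
Conditions: H2 (1 atm), Pd/CaCO3 poisoned with Pb(OAc)2, quinoline, EtOAc, 23 °C
Reagents that add atoms: none
Why: Lindlar semihydrogenation delivers both hydrogens syn from the poisoned palladium surface to give the Z-alkene, and the poisoned catalyst should neither over-reduce nor cleave the aryl benzyl ether.

Step 6
Reactants: 8 (S,Z)-5-[4-(benzyloxy)-3,5-dimethoxyphenyl]pent-3-en-2-ol
Product: 9 (S,Z)-5-[4-(benzyloxy)-3,5-dimethoxyphenyl]pent-3-en-2-yl bromoacetate
Conditions: BrCH2COBr, NaHCO3, MeCN, 0 °C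
Reagents that add atoms: bromoacetyl bromide, BrCC(Br)=O
Why: O-acylation of the secondary allylic alcohol with an acyl bromide proceeds with retention at the carbinol carbon, and the cold bicarbonate-buffered medium should avoid allylic ionisation.

Step 7
Reactants: 9 (S,Z)-5-[4-(benzyloxy)-3,5-dimethoxyphenyl]pent-3-en-2-yl bromoacetate
Product: 12 (S,Z)-5-[4-(benzyloxy)-3,5-dimethoxyphenyl]pent-3-en-2-yl diazoacetate, via N-alkylated ditosylhydrazine 10 (not isolated), via glyoxylate tosylhydrazone 11 (not isolated)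
Conditions: TsNHNHTs, DBU, THF, 0 °C
Reagents that add atoms: N,N'-ditosylhydrazine, Cc1ccc(cc1)S(=O)(=O)NNS(=O)(=O)c1ccc(C)cc1
Why: Fukuyama diazoacetate synthesis, in which N-alkylation of the ditosylhydrazine by the bromoacetate is followed by two DBU-induced losses of p-toluenesulfinate (the second of Bamford–Stevens type), should give the diazo ester at 0 °C without heating the allylic ester.

Step 8
Reactants: 12 (S,Z)-5-[4-(benzyloxy)-3,5-dimethoxyphenyl]pent-3-en-2-yl diazoacetate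
Product: 13 (S,Z)-5-[4-(benzyloxy)-3,5-dimethoxyphenyl]pent-3-en-2-yl (tert-butyldimethylsilyl)diazoacetate
Conditions: tBuMe2SiOTf, iPr2NEt, Et2O, −78 → 0 °C
Reagents that add atoms: tert-butyldimethylsilyl triflate, CC(C)(C)[Si](C)(C)OS(=O)(=O)C(F)(F)F
Why: Electrophilic C-silylation of the nucleophilic diazo carbon by a silyl triflate with a hindered amine base is the standard entry to silyl diazoacetates.

Step 9
Reactants: 13 (S,Z)-5-[4-(benzyloxy)-3,5-dimethoxyphenyl]pent-3-en-2-yl (tert-butyldimethylsilyl)diazoacetate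
Product: 14 (S,Z)-5-[4-(benzyloxy)-3,5-dimethoxyphenyl]pent-3-en-2-yl (tert-butyldimethylsilyl)glyoxylate
Conditions: dimethyldioxirane (1.05 equiv, titrated acetone solution), CH2Cl2, −78 → −30 °C
Reagents that add atoms: dimethyldioxirane, CC1(C)OO1
Why: Oxygen-atom transfer from the dioxirane to the electron-rich diazo carbon with loss of N2 should give the acylsilane keto ester, and with one equivalent at low temperature it should outrun epoxidation of the Z-alkene, which is deactivated by its allylic acyloxy group.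

Step 10
Reactants: 15 vanillyl alcohol
Product: 16 [4-(benzyloxy)-3-methoxyphenyl]methanol
Conditions: BnBr, K2CO3, acetone, reflux
Reagents that add atoms: benzyl bromide, BrCc1ccccc1
Why: Williamson ether synthesis in which carbonate deprotonates only the phenol, so O-benzylation is selective over the benzylic alcohol.

Step 11
Reactants: 16 [4-(benzyloxy)-3-methoxyphenyl]methanol
Product: 17 4-(benzyloxy)-3-methoxybenzyl chloride
Conditions: SOCl2, CH2Cl2, 0 °C
Reagents that add atoms: thionyl chloride, ClS(Cl)=O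
Why: Chlorination with SOCl2 through the chlorosulfite should be fast at the electron-rich benzylic position.

Step 12
Reactants: 17 4-(benzyloxy)-3-methoxybenzyl chloride
Product: 18 [4-(benzyloxy)-3-methoxybenzyl]magnesium chloride (titrated THF solution, used at once)
Conditions: Mg turnings (3 equiv, I2-activated), THF, 0 °C, slow addition of 17 at high dilution
Reagents that add atoms: magnesium, [Mg]
Why: Grignard formation by insertion of magnesium into the benzylic C–Cl bond, run cold and dilute with slow addition so that the halide concentration stays low and homocoupling is suppressed.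

Step 13
Reactants: 14 (S,Z)-5-[4-(benzyloxy)-3,5-dimethoxyphenyl]pent-3-en-2-yl (tert-butyldimethylsilyl)glyoxylate; 18 [4-(benzyloxy)-3-methoxybenzyl]magnesium chloride
Product: 22 (2S,3S,E)-2-[4-(benzyloxy)-3-methoxybenzyl]-3-[4-(benzyloxy)-3,5-dimethoxybenzyl]-2-(tert-butyldimethylsilyloxy)hex-4-enoic acid, via magnesium alkoxide adduct 19 (not isolated), via (Z)-magnesium enolate 20 (not isolated), via chloromagnesium carboxylate 21 (not isolated)
Conditions: 18 (1.2 equiv) added to 14, THF, −78 °C, 30 min; warm to 23 °C, 4 h; 1 M HCl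
Reagents that add atoms: none
Why: The benzylmagnesium reagent adds to the acylsilane carbonyl of 14, the more electrophilic, ketone-like carbonyl, to give alkoxide 19 with magnesium bridging the alkoxide and the ester carbonyl oxygen; [1,2]-Brook migration of silicon from carbon to oxygen out of this five-membered chelate then gives the (Z)-glycolate enolate 20, with the silyloxy group cis to the O–Mg oxygen and the ring A benzyl cis to the allylic oxygen. This is the known nucleophile addition/Brook/Ireland–Claisen cascade of allylic silyl glyoxylates with organomagnesium reagents, run here with a benzylic Grignard reagent; it forms the C3–CH2(ring A) and C3–C4 bonds and closes no ring. On warming, 20 undergoes the [3,3] shift through a chair in which the carbinol methyl is equatorial, because an axial methyl would meet the axial ring B benzyl of the Z-alkene in a 1,3-diaxial clash, and in which both benzyl groups are axial and so end anti across the new bond. C4 (C3 of the acid) is set by suprafacial transfer of chirality from the (S)-carbinol carbon through the Z-alkene, and C3 (C2 of the acid) by the enolate geometry within the same chair, which should give the (2S,3S) acid with an E-propenyl group. The step needs attack at the acylsilane only, secured by its higher electrophilicity and by the Brook shift, which converts the alkoxide into an unreactive enolate before a second addition can occur. It also needs a single enolate geometry, secured by the chelated alkoxide from which silicon migrates.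

Step 14
Reactants: 22 (2S,3S,E)-2-[4-(benzyloxy)-3-methoxybenzyl]-3-[4-(benzyloxy)-3,5-dimethoxybenzyl]-2-(tert-butyldimethylsilyloxy)hex-4-enoic acid
Product: 24 (2S,3R)-2-[4-(benzyloxy)-3-methoxybenzyl]-3-[4-(benzyloxy)-3,5-dimethoxybenzyl]-2-(tert-butyldimethylsilyloxy)-4-oxobutanoic acid, via vicinal diol 23 (not isolated)
Conditions: OsO4 (2 mol %), NaIO4 (4 equiv), 2,6-lutidine, dioxane/H2O 3:1, 23 °C; used crude
Reagents that add atoms: osmium tetroxide, O=[Os](=O)(=O)=O; sodium periodate, [Na+].[O-]I(=O)(=O)=O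
Why: Lemieux–Johnson oxidation (osmium-catalysed dihydroxylation of the propenyl group, then periodate glycol cleavage) should cut the alkene to the aldehyde, and the lutidine buffer keeps the acid as its carboxylate and should spare both the stereocentre next to the new aldehyde and the electron-rich rings.

Step 15
Reactants: 24 (2S,3R)-2-[4-(benzyloxy)-3-methoxybenzyl]-3-[4-(benzyloxy)-3,5-dimethoxybenzyl]-2-(tert-butyldimethylsilyloxy)-4-oxobutanoic acid
Product: 26 (3S,4S)-3-[4-(benzyloxy)-3-methoxybenzyl]-4-[4-(benzyloxy)-3,5-dimethoxybenzyl]-3-(tert-butyldimethylsilyloxy)oxolan-2-one, via hydroxy acid 25 (not isolated)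
Conditions: NaBH4, MeOH, 0 °C; then 1 M HCl to pH 2, 23 °C
Reagents that add atoms: none
Why: Borohydride reduction of the aldehyde gives the γ-hydroxy acid, and acidification induces 5-exo-trig lactonisation to ring C, favoured by the quaternary C3, without touching either stereocentre or the hindered tertiary silyl ether.

Step 16
Reactants: 26 (3S,4S)-3-[4-(benzyloxy)-3-methoxybenzyl]-4-[4-(benzyloxy)-3,5-dimethoxybenzyl]-3-(tert-butyldimethylsilyloxy)oxolan-2-one
Product: 27 (3S,4S)-3-[4-(benzyloxy)-3-methoxybenzyl]-4-[4-(benzyloxy)-3,5-dimethoxybenzyl]-3-hydroxyoxolan-2-one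
Conditions: 48% aq. HF, MeCN, 23 °C
Reagents that add atoms: none
Why: Desilylation driven by the strong Si–F bond frees the tertiary alcohol under acidic conditions that keep the lactone closed, which a basic fluoride source might open.

Step 17
Reactants: 27 (3S,4S)-3-[4-(benzyloxy)-3-methoxybenzyl]-4-[4-(benzyloxy)-3,5-dimethoxybenzyl]-3-hydroxyoxolan-2-one
Product: 28 (3S,4S)-3-hydroxy-3-(4-hydroxy-3-methoxybenzyl)-4-(4-hydroxy-3,5-dimethoxybenzyl)oxolan-2-one (CNP0315014.1)
Conditions: H2 (1 atm), 10% Pd/C, EtOAc/MeOH, 23 °C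
Reagents that add atoms: none
Why: Catalytic hydrogenolysis of the two aryl benzyl ethers should release both phenols, no other reducible group being left in the molecule.

**Compound list**

1 | syringaldehyde | COc1cc(C=O)cc(OC)c1O | starting material
2 | 4-(benzyloxy)-3,5-dimethoxybenzaldehyde | COc1cc(C=O)cc(OC)c1OCc1ccccc1 | intermediate
3 | [4-(benzyloxy)-3,5-dimethoxyphenyl]methanol | COc1cc(CO)cc(OC)c1OCc1ccccc1 | intermediate
4 | 4-(benzyloxy)-3,5-dimethoxybenzyl bromide | COc1cc(CBr)cc(OC)c1OCc1ccccc1 | intermediate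
5 | (S)-but-3-yn-2-ol | C[C@@H](C#C)O | starting material
6 | bromomagnesium (S)-4-(bromomagnesio)but-3-yn-2-olate | C[C@@H](C#C[Mg]Br)O[Mg]Br | intermediate
7 | (S)-5-[4-(benzyloxy)-3,5-dimethoxyphenyl]pent-3-yn-2-ol | C[C@@H](C#CCc1cc(OC)c(OCc2ccccc2)c(OC)c1)O | intermediate
8 | (S,Z)-5-[4-(benzyloxy)-3,5-dimethoxyphenyl]pent-3-en-2-ol | C[C@@H](/C=C\Cc1cc(OC)c(OCc2ccccc2)c(OC)c1)O | intermediate
9 | (S,Z)-5-[4-(benzyloxy)-3,5-dimethoxyphenyl]pent-3-en-2-yl bromoacetate | C[C@@H](/C=C\Cc1cc(OC)c(OCc2ccccc2)c(OC)c1)OC(=O)CBr | intermediate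
10 | (S,Z)-5-[4-(benzyloxy)-3,5-dimethoxyphenyl]pent-3-en-2-yl [1,2-bis(p-tolylsulfonyl)hydrazinyl]acetate | C[C@@H](/C=C\Cc1cc(OC)c(OCc2ccccc2)c(OC)c1)OC(=O)CN(NS(=O)(=O)c1ccc(C)cc1)S(=O)(=O)c1ccc(C)cc1 | intermediate
11 | (S,Z)-5-[4-(benzyloxy)-3,5-dimethoxyphenyl]pent-3-en-2-yl glyoxylate p-tolylsulfonylhydrazone | C[C@@H](/C=C\Cc1cc(OC)c(OCc2ccccc2)c(OC)c1)OC(=O)C=NNS(=O)(=O)c1ccc(C)cc1 | intermediate
12 | (S,Z)-5-[4-(benzyloxy)-3,5-dimethoxyphenyl]pent-3-en-2-yl diazoacetate | C[C@@H](/C=C\Cc1cc(OC)c(OCc2ccccc2)c(OC)c1)OC(=O)C=[N+]=[N-] | intermediate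
13 | (S,Z)-5-[4-(benzyloxy)-3,5-dimethoxyphenyl]pent-3-en-2-yl (tert-butyldimethylsilyl)diazoacetate | C[C@@H](/C=C\Cc1cc(OC)c(OCc2ccccc2)c(OC)c1)OC(=O)C(=[N+]=[N-])[Si](C)(C)C(C)(C)C | intermediate
14 | (S,Z)-5-[4-(benzyloxy)-3,5-dimethoxyphenyl]pent-3-en-2-yl (tert-butyldimethylsilyl)glyoxylate | C[C@@H](/C=C\Cc1cc(OC)c(OCc2ccccc2)c(OC)c1)OC(=O)C(=O)[Si](C)(C)C(C)(C)C | intermediate
15 | vanillyl alcohol | COc1cc(CO)ccc1O | starting material
16 | [4-(benzyloxy)-3-methoxyphenyl]methanol | COc1cc(CO)ccc1OCc1ccccc1 | intermediate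
17 | 4-(benzyloxy)-3-methoxybenzyl chloride | COc1cc(CCl)ccc1OCc1ccccc1 | intermediate
18 | [4-(benzyloxy)-3-methoxybenzyl]magnesium chloride | COc1cc(C[Mg]Cl)ccc1OCc1ccccc1 | intermediate
19 | chloromagnesium alkoxide of (S,Z)-5-[4-(benzyloxy)-3,5-dimethoxyphenyl]pent-3-en-2-yl 3-[4-(benzyloxy)-3-methoxyphenyl]-2-hydroxy-2-(tert-butyldimethylsilyl)propanoate (both configurations at the new carbinol carbon) | C[C@@H](/C=C\Cc1cc(OC)c(OCc2ccccc2)c(OC)c1)OC(=O)C(O[Mg]Cl)(Cc1ccc(OCc2ccccc2)c(OC)c1)[Si](C)(C)C(C)(C)C | intermediate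
20 | (Z)-chloromagnesium enolate of (S,Z)-5-[4-(benzyloxy)-3,5-dimethoxyphenyl]pent-3-en-2-yl 3-[4-(benzyloxy)-3-methoxyphenyl]-2-(tert-butyldimethylsilyloxy)propanoate (silyloxy cis to O–Mg) | C[C@@H](/C=C\Cc1cc(OC)c(OCc2ccccc2)c(OC)c1)O/C(O[Mg]Cl)=C(/O[Si](C)(C)C(C)(C)C)Cc1ccc(OCc2ccccc2)c(OC)c1 | intermediate
21 | chloromagnesium salt of acid 22 | COc1cc(C[C@@](O[Si](C)(C)C(C)(C)C)(C(=O)O[Mg]Cl)[C@H](/C=C/C)Cc2cc(OC)c(OCc3ccccc3)c(OC)c2)ccc1OCc1ccccc1 | intermediate
22 | (2S,3S,E)-2-[4-(benzyloxy)-3-methoxybenzyl]-3-[4-(benzyloxy)-3,5-dimethoxybenzyl]-2-(tert-butyldimethylsilyloxy)hex-4-enoic acid | COc1cc(C[C@@](O[Si](C)(C)C(C)(C)C)(C(=O)O)[C@H](/C=C/C)Cc2cc(OC)c(OCc3ccccc3)c(OC)c2)ccc1OCc1ccccc1 | intermediate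
23 | (2S,3S)-2-[4-(benzyloxy)-3-methoxybenzyl]-3-[4-(benzyloxy)-3,5-dimethoxybenzyl]-2-(tert-butyldimethylsilyloxy)-4,5-dihydroxyhexanoic acid (diastereomers at C4 and C5) | COc1cc(C[C@@](O[Si](C)(C)C(C)(C)C)(C(=O)O)[C@H](C(O)C(C)O)Cc2cc(OC)c(OCc3ccccc3)c(OC)c2)ccc1OCc1ccccc1 | intermediate
24 | (2S,3R)-2-[4-(benzyloxy)-3-methoxybenzyl]-3-[4-(benzyloxy)-3,5-dimethoxybenzyl]-2-(tert-butyldimethylsilyloxy)-4-oxobutanoic acid (descriptor at C3 changes by priority only) | COc1cc(C[C@@](O[Si](C)(C)C(C)(C)C)(C(=O)O)[C@H](C=O)Cc2cc(OC)c(OCc3ccccc3)c(OC)c2)ccc1OCc1ccccc1 | intermediate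
25 | (2S,3S)-2-[4-(benzyloxy)-3-methoxybenzyl]-3-[4-(benzyloxy)-3,5-dimethoxybenzyl]-2-(tert-butyldimethylsilyloxy)-4-hydroxybutanoic acid | COc1cc(C[C@@](O[Si](C)(C)C(C)(C)C)(C(=O)O)[C@H](CO)Cc2cc(OC)c(OCc3ccccc3)c(OC)c2)ccc1OCc1ccccc1 | intermediate
26 | (3S,4S)-3-[4-(benzyloxy)-3-methoxybenzyl]-4-[4-(benzyloxy)-3,5-dimethoxybenzyl]-3-(tert-butyldimethylsilyloxy)oxolan-2-one | COc1cc(C[C@@]2(O[Si](C)(C)C(C)(C)C)C(=O)OC[C@@H]2Cc2cc(OC)c(OCc3ccccc3)c(OC)c2)ccc1OCc1ccccc1 | intermediate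
27 | (3S,4S)-3-[4-(benzyloxy)-3-methoxybenzyl]-4-[4-(benzyloxy)-3,5-dimethoxybenzyl]-3-hydroxyoxolan-2-one | COc1cc(C[C@@]2(O)C(=O)OC[C@@H]2Cc2cc(OC)c(OCc3ccccc3)c(OC)c2)ccc1OCc1ccccc1 | intermediate
28 | (3S,4S)-3-hydroxy-3-(4-hydroxy-3-methoxybenzyl)-4-(4-hydroxy-3,5-dimethoxybenzyl)oxolan-2-one | COc1cc(C[C@@]2(O)C(=O)OC[C@@H]2Cc2cc(OC)c(O)c(OC)c2)ccc1O | target

**Step count**

Total: 17 steps. Longest linear sequence: 14 steps (steps 1–9 and 13–17, from syringaldehyde 1); the ring A branch (steps 10–12) joins at step 13.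

**Steps most likely to fail, with fallbacks**

Step 13. The [3,3] shift of the tetrasubstituted magnesium enolate may be slow, so that the enolate is merely protonated on work-up. The enolate geometry may also not be uniform, which would erode the C3/C4 diastereoselectivity, and the benzylic reagent may react through its ortho carbon. The fallback sets out from alcohol 8 (with chloride 17) and comes back at target 28; it sets the same two bonds by a chelation-controlled Ireland–Claisen rearrangement of an α-benzyloxy ester. Benzyloxyacetic acid is doubly deprotonated (LiN(iPr)2, 2.2 equiv, THF, −78 → 0 °C) and C-alkylated with 17 to give racemic 2-(benzyloxy)-3-[4-(benzyloxy)-3-methoxyphenyl]propanoic acid F1. Steglich esterification with 8 (DCC, DMAP, CH2Cl2) gives (S,Z)-5-[4-(benzyloxy)-3,5-dimethoxyphenyl]pent-3-en-2-yl 2-(benzyloxy)-3-[4-(benzyloxy)-3-methoxyphenyl]propanoate F2, whose two α-epimers converge on enolisation. LiN(iPr)2 in THF at −78 °C should give the lithium-chelated (Z)-enolate F3, with the benzyloxy oxygen bound to lithium and hence cis to O–Li, the same geometry as in 20. Me3SiCl/Et3N traps it as the (Z)-trimethylsilyl ketene acetal F4, which on warming to 23 °C should rearrange through the same chair to the trimethylsilyl ester F5. Work-up hydrolyses this to (2S,3S,E)-2-(benzyloxy)-2-[4-(benzyloxy)-3-methoxybenzyl]-3-[4-(benzyloxy)-3,5-dimethoxybenzyl]hex-4-enoic acid F6. Under the conditions of steps 14 and 15, F6 should pass through the 4,5-diol F7 to the 4-oxobutanoic acid F8, and then through the 4-hydroxybutanoic acid F9 to (3S,4S)-3-(benzyloxy)-3-[4-(benzyloxy)-3-methoxybenzyl]-4-[4-(benzyloxy)-3,5-dimethoxybenzyl]oxolan-2-one F10. Hydrogenolysis of all three benzyl ethers (H2, Pd(OH)2/C, EtOAc/MeOH) then gives 28.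

Step 9. The dioxirane may epoxidise the Z-alkene, or oxidise the electron-rich rings, in competition with oxygen transfer to the diazo carbon. The fallback sets out from alkynol 7 and comes back at 14; the oxidation is done before the alkene exists, since an internal alkyne is far less reactive toward a dioxirane. Bromoacetylation of 7 (BrCH2COBr, NaHCO3, MeCN, 0 °C) gives (S)-5-[4-(benzyloxy)-3,5-dimethoxyphenyl]pent-3-yn-2-yl bromoacetate F11. TsNHNHTs/DBU converts it, by way of the N-alkylated ditosylhydrazine F12 and the glyoxylate tosylhydrazone F13, into the propargylic diazoacetate F14. C-Silylation (tBuMe2SiOTf, iPr2NEt, Et2O) gives the silyl diazoacetate F15, and dimethyldioxirane gives (S)-5-[4-(benzyloxy)-3,5-dimethoxyphenyl]pent-3-yn-2-yl (tert-butyldimethylsilyl)glyoxylate F16. Semihydrogenation of F16 over Pd/CaCO3 poisoned with Pb(OAc)2 (quinoline, EtOAc) then gives 14.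

Step 12. The electron-rich benzylic chloride may homocouple with the organomagnesium as it forms at the metal surface (Wurtz coupling), leaving the 1,2-diarylethane and a weak reagent solution. The fallback sets out from 17 and comes back at 18; the benzylic carbanion is generated with no benzylic halide present. Displacement of chloride by Bu3SnLi (from Bu3SnH and LiN(iPr)2, THF, −78 °C) gives tributyl[4-(benzyloxy)-3-methoxybenzyl]stannane F17. Tin–lithium exchange with MeLi (THF, −78 °C) gives [4-(benzyloxy)-3-methoxybenzyl]lithium F18, and transmetalation with anhydrous MgCl2 (THF, −78 → 0 °C) gives 18.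

**Further compounds**

F1 | step 13 | 2-(benzyloxy)-3-[4-(benzyloxy)-3-methoxyphenyl]propanoic acid (racemic) | COc1cc(CC(OCc2ccccc2)C(=O)O)ccc1OCc1ccccc1
F2 | step 13 | (S,Z)-5-[4-(benzyloxy)-3,5-dimethoxyphenyl]pent-3-en-2-yl 2-(benzyloxy)-3-[4-(benzyloxy)-3-methoxyphenyl]propanoate (both α-epimers) | C[C@@H](/C=C\Cc1cc(OC)c(OCc2ccccc2)c(OC)c1)OC(=O)C(OCc1ccccc1)Cc1ccc(OCc2ccccc2)c(OC)c1
F3 | step 13 | lithium-chelated (Z)-enolate of F2 | C[C@@H](/C=C\Cc1cc(OC)c(OCc2ccccc2)c(OC)c1)O/C(O[Li])=C(/OCc1ccccc1)Cc1ccc(OCc2ccccc2)c(OC)c1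
F4 | step 13 | (Z)-trimethylsilyl ketene acetal of F2 | C[C@@H](/C=C\Cc1cc(OC)c(OCc2ccccc2)c(OC)c1)O/C(O[Si](C)(C)C)=C(/OCc1ccccc1)Cc1ccc(OCc2ccccc2)c(OC)c1
F5 | step 13 | trimethylsilyl (2S,3S,E)-2-(benzyloxy)-2-[4-(benzyloxy)-3-methoxybenzyl]-3-[4-(benzyloxy)-3,5-dimethoxybenzyl]hex-4-enoate | COc1cc(C[C@@](OCc2ccccc2)(C(=O)O[Si](C)(C)C)[C@H](/C=C/C)Cc2cc(OC)c(OCc3ccccc3)c(OC)c2)ccc1OCc1ccccc1
F6 | step 13 | (2S,3S,E)-2-(benzyloxy)-2-[4-(benzyloxy)-3-methoxybenzyl]-3-[4-(benzyloxy)-3,5-dimethoxybenzyl]hex-4-enoic acid | COc1cc(C[C@@](OCc2ccccc2)(C(=O)O)[C@H](/C=C/C)Cc2cc(OC)c(OCc3ccccc3)c(OC)c2)ccc1OCc1ccccc1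
F7 | step 13 | (2S,3S)-2-(benzyloxy)-2-[4-(benzyloxy)-3-methoxybenzyl]-3-[4-(benzyloxy)-3,5-dimethoxybenzyl]-4,5-dihydroxyhexanoic acid (diastereomers at C4 and C5) | COc1cc(C[C@@](OCc2ccccc2)(C(=O)O)[C@H](C(O)C(C)O)Cc2cc(OC)c(OCc3ccccc3)c(OC)c2)ccc1OCc1ccccc1
F8 | step 13 | (2S,3R)-2-(benzyloxy)-2-[4-(benzyloxy)-3-methoxybenzyl]-3-[4-(benzyloxy)-3,5-dimethoxybenzyl]-4-oxobutanoic acid | COc1cc(C[C@@](OCc2ccccc2)(C(=O)O)[C@H](C=O)Cc2cc(OC)c(OCc3ccccc3)c(OC)c2)ccc1OCc1ccccc1
F9 | step 13 | (2S,3S)-2-(benzyloxy)-2-[4-(benzyloxy)-3-methoxybenzyl]-3-[4-(benzyloxy)-3,5-dimethoxybenzyl]-4-hydroxybutanoic acid | COc1cc(C[C@@](OCc2ccccc2)(C(=O)O)[C@H](CO)Cc2cc(OC)c(OCc3ccccc3)c(OC)c2)ccc1OCc1ccccc1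
F10 | step 13 | (3S,4S)-3-(benzyloxy)-3-[4-(benzyloxy)-3-methoxybenzyl]-4-[4-(benzyloxy)-3,5-dimethoxybenzyl]oxolan-2-one | COc1cc(C[C@@]2(OCc3ccccc3)C(=O)OC[C@@H]2Cc2cc(OC)c(OCc3ccccc3)c(OC)c2)ccc1OCc1ccccc1
F11 | step 9 | (S)-5-[4-(benzyloxy)-3,5-dimethoxyphenyl]pent-3-yn-2-yl bromoacetate | C[C@@H](C#CCc1cc(OC)c(OCc2ccccc2)c(OC)c1)OC(=O)CBr
F12 | step 9 | (S)-5-[4-(benzyloxy)-3,5-dimethoxyphenyl]pent-3-yn-2-yl [1,2-bis(p-tolylsulfonyl)hydrazinyl]acetate | C[C@@H](C#CCc1cc(OC)c(OCc2ccccc2)c(OC)c1)OC(=O)CN(NS(=O)(=O)c1ccc(C)cc1)S(=O)(=O)c1ccc(C)cc1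
F13 | step 9 | (S)-5-[4-(benzyloxy)-3,5-dimethoxyphenyl]pent-3-yn-2-yl glyoxylate p-tolylsulfonylhydrazone | C[C@@H](C#CCc1cc(OC)c(OCc2ccccc2)c(OC)c1)OC(=O)C=NNS(=O)(=O)c1ccc(C)cc1
F14 | step 9 | (S)-5-[4-(benzyloxy)-3,5-dimethoxyphenyl]pent-3-yn-2-yl diazoacetate | C[C@@H](C#CCc1cc(OC)c(OCc2ccccc2)c(OC)c1)OC(=O)C=[N+]=[N-]
F15 | step 9 | (S)-5-[4-(benzyloxy)-3,5-dimethoxyphenyl]pent-3-yn-2-yl (tert-butyldimethylsilyl)diazoacetate | C[C@@H](C#CCc1cc(OC)c(OCc2ccccc2)c(OC)c1)OC(=O)C(=[N+]=[N-])[Si](C)(C)C(C)(C)C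
F16 | step 9 | (S)-5-[4-(benzyloxy)-3,5-dimethoxyphenyl]pent-3-yn-2-yl (tert-butyldimethylsilyl)glyoxylate | C[C@@H](C#CCc1cc(OC)c(OCc2ccccc2)c(OC)c1)OC(=O)C(=O)[Si](C)(C)C(C)(C)C
F17 | step 12 | tributyl[4-(benzyloxy)-3-methoxybenzyl]stannane | CCCC[Sn](CCCC)(CCCC)Cc1ccc(OCc2ccccc2)c(OC)c1
F18 | step 12 | [4-(benzyloxy)-3-methoxybenzyl]lithium | [Li]Cc1ccc(OCc2ccccc2)c(OC)c1
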